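- Our reckoning starts from the leftover: L still unreacted at the end. J is then what has gone in, less that small correction.

in all of them: D 1.74 mM; E 10 mol%

| flask | L | remark | time |
|---|---|---|---|
| Wednesday's | 0.029 M (fed, over 0.60 h) | run made earlier |  |
| Friday's | 0.044 M (fed, over 0.60 h) | run made earlier |  |
| north | 0.058 M (fed, over 0.60 h) |  | 2.5 h |
| east | 0.058 M (fed, over 2.0 h) |  | 2.5 h |
| south-east | 0.058 M (fed, over 6.0 h) |  | 2.5 h |

| run | time / h | J / % | L / % |
|---|---|---|---|
| Wednesday's | 0.200 | 1.0 | 31.0 |
| Wednesday's | 0.667 | 37.9 | 62.8 |
| Wednesday's | 1.00 | 67.6 | 32.3 |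
| Wednesday's | 1.50 | 88.6 | 11.6 |
| Wednesday's | 2.50 | 98.7 | 1.3 |
| Wednesday's | 3.00 | 98.3 | 1.4 |
| Friday's | 0.250 | 5.5 | 37.4 |
| Friday's | 0.417 | 18.6 | 51.3 |
| Friday's | 0.667 | 55.4 | 45.2 |
| Friday's | 1.00 | 84.3 | 15.3 |
| Friday's | 2.00 | 98.7 | 0.4 |
| Friday's | 3.00 | 100.0 | 0.4 |

(readings scatter by 0.5 percentage points)

- steps thought possible: L + E -> Q + J; L + Q -> J + Q; Q + D -> G; 2 E -> X
- percentages count the whole charge, also what has not yet gone in
- "hardly changes" means that all values lie within two and a half points (for a concentration: within two and a half percent of the largest)

1. amount of J at the end, in percent of the L charged for north, east, south-east, in this order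
2. how that number moves from the first to the last of them (hardly changes / rises all the way / falls all the way / rises, then falls / falls, then rises)

- Once the feed has stopped, L falls by a roughly steady factor per hour (pseudo-first-order): Wednesday's tail reads 2.05 /h and Friday's 3.25 /h. That is a factor 1.59 for a charge factor 1.52, so, at the same loading of E, we scale Friday's tail to the new charge and get 4.29 /h.
- Friday's tail times Friday's own dosing time gives 1.95; this feed number counts the lifetimes of L that fit into one feed. In our reckoning it grows with the charge and with the dosing time, at the same loading of E, so south-east's is 25.7. While a long feed runs, we expect L to stand where use matches supply, at about one over the feed number of the charge.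
- South-east at 2.5 h has received 41.7%, and we reckon 3.89% as L, so we expect J at 37.8%.
- East has a feed number of 8.58, and by our reckoning the tail after its feed leaves 1.37% as L, so we expect J at 98.6%.
- North's feed is short, but even a whole charge standing at the end of its feed would shrink to 0.0290%, so J is about 100%.
- One number is not quite enough: on Wednesday at 0.200 h, J is 1.0% of the 33.3% fed. The tail's rate does not hold from the start of that feed, so our south-east leftover is probably too small.
- The forecast gives 99.9%, 98.6% and 37.5%, and falls all the way, noting “These rates scale roughly with E”. Its south-east figure lies slightly below ours.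
- The flasks give 100%, 97.4% and 34.6%, and falls all the way, so the forecast stands.

    L + E → Q + J (k = 120 /M/h)
    L + Q → J + Q, rate k2*[Q]*[L] (k = 1110 /M/h)
    Q + D → G (k = 187 /M/h)
    2 E → X (k = 42.5 /M/h)

- In south-east at 2.50 h, [Q] is 0.00210 M, which gives L a lifetime of 0.429 h in the chain step, shorter than the 6.0 h feed; the feed number is then 14.0 instead of our 25.7, and one over it is 7.15%, beside 7.05% of L in the flask. East in mid-feed at 1.25 h, with [Q] at 0.00289 M, has a feed number of 6.42, which gives 15.6%, beside a simulated L of 16.4%.

All runs are calculated for an exercise; scatter was added.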